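The meeting opened on the time of reading: autumn, dusk and spring are each read at 80 min, so the question was whether target has stopped moving by then, and at what level.

| flask | substrate | temperature | remark | time |
|---|---|---|---|---|
| Tuesday's | 1.3 M | −19 °C | run made earlier |  |
| Wednesday's | 3 M | −5 °C | run made earlier |  |
| autumn | 2.0 M |  | at 0 °C until 25 min, from then on at −25 °C | 80 min |
| dusk | 2.0 M | −25 °C |  | 80 min |
| spring | 2.0 M | 0 °C |  | 80 min |

| run | time / min | target / % |
|---|---|---|
| Tuesday's | 8.00 | 1.7 |
| Tuesday's | 25.0 | 4.8 |
| Tuesday's | 40.0 | 5.5 |
| Tuesday's | 60.0 | 6.2 |
| Tuesday's | 90.0 | 6.4 |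
| Wednesday's | 3.00 | 5.8 |
| Wednesday's | 10.0 | 8.8 |
| Wednesday's | 15.0 | 10.6 |
| Wednesday's | 20.0 | 11.7 |
| Wednesday's | 30.0 | 12.4 |

(each reading ± 0.5 percentage points)

* the flask with the highest amount of target, in percent of the substrate charged ("all alike" if they lie within 1.5 percentage points) (autumn / dusk / spring / all alike)
* final target, as a percentage of the substrate charged, in autumn
* final target, as a percentage of the substrate charged, in dusk
* final target, as a percentage of the substrate charged, in spring

- the analysis behind the earlier runs scatters by 0.5 percentage points, standard deviation

It was noted that Tuesday's last readings, 6.2 % and 6.4 %, differ by 0.2 percentage points against a scatter of 0.5 points, so that run reads as a plateau, a quasi-steady level. Wednesday's run ended at 12.4 %.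

The author of the forecast argued that the plateau follows mass action, “so the flasks should match”, and gave autumn 9.3 %, dusk 9 % and spring 9.6 %, with the answer all alike. The forecast kept a temperature-led plateau as its alternative and widened its ranges for it.

I, taking the minutes, said that the two runs moved substrate and temperature together, and I reckoned on that alternative. Taking the last reading of each run as its plateau, and laying the whole difference on temperature as an assumption, the natural log of the plateau climbs 0.0472 K⁻¹; I named this the plateau slope. Carried from Tuesday's −19 °C down to −25 °C, it puts the cold plateau at 4.82 %. Carried from Wednesday's −5 °C up to 0 °C, it puts the warm plateau at 15.7 %. My reckoning therefore had spring above dusk, and autumn between them, coming down toward the cold plateau after its change at 25 min. The thing to watch is how far above that plateau autumn stands at its reading.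

The flasks gave spring 21.9 %, autumn 10.0 % and dusk 3.75 %, so the answer is spring.

    substrate → target (k = 0.0580 min⁻¹, Ea = 91.0 kJ mol⁻¹)
    substrate → side product A (k = 0.0240 min⁻¹, Ea = 81.0 kJ mol⁻¹)
    target ⇌ isomer of the product (K = 0.740, k = 0.300 min⁻¹, Ea = 68.0 kJ mol⁻¹, ΔH = −74.0 kJ mol⁻¹)
    substrate + target → side product B (k = 0.0720 M⁻¹ min⁻¹, Ea = 71.0 kJ mol⁻¹)
    (constants at 0 °C)

Spring stands 6.2 points above my reckoned warm plateau, and dusk 1.1 points below my reckoned cold one. In autumn the excess over the cold plateau shrank from 16 points at the change to 5.2 points at 80.0 min, on average a rate of 0.0206 min⁻¹. At that reading of autumn target was being made at 0.0481 of the rate at which it was used up, each step taken net. The neighbouring flask is autumn read at 2.5 h, and the same rate gives it 6.04 %. That flask holds 4.72 % of target.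

(Readings and results come from a simulation with constants of no real substance; scatter was added.)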